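The readings were generated by integration on assumed constants; noise was put on by code.

The earlier epsilon and gamma runs each stir a solid electrophile with nucleophile in a closed flask, and Thursday's and Wednesday's flasks repeat them with other equivalents and a longer time.

| flask | solid electrophile | nucleophile | remark | time |
|---|---|---|---|---|
| epsilon | 2 M | 0.93 equiv | run made earlier |  |
| gamma | 2 M | 1.2 equiv | run made earlier |  |
| Thursday's | 2.0 M | 1.00 equiv |  | 25 min |
| Wednesday's | 2.0 M | 1.30 equiv |  | 25 min |

- epsilon (time / min: solid electrophile / %, target / %): 1.50: 91.3, 1.5; 4.00: 79.7, 7.3; 8.00: 62.2, 17.0; 12.0: 46.7, 22.9
- gamma (time / min: solid electrophile / %, target / %): 3.00: 84.3, 6.0; 6.00: 70.6, 13.9; 10.0: 52.5, 23.7; 12.0: 44.6, 27.4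

(readings scatter by 0.3 percentage points)

- at the start none of the solid electrophile is in solution
- what has only dissolved of solid electrophile counts as not reacted

* part of the solid electrophile that has reacted (what has only dissolved counts as not reacted) at the end, Thursday's
* part of the solid electrophile that has reacted (what has only dissolved counts as not reacted) at the end, Wednesday's
* what raising the equivalents of nucleophile from its lowest to its highest value here does to the part of the solid electrophile that has reacted (what has only dissolved counts as not reacted) (changes below 5 percentage points count as none) (no change / it falls / it rises)

At 12.0 min the gamma run, with 1.2 equiv of nucleophile against 0.93 equiv in the epsilon run, shows solid electrophile at 44.6% against 46.7%, a gap of 2.1 percentage points, yet target at 27.4% against 22.9%, a gap of 4.5 points. How can the nucleophile move the target and barely touch the solid? The two fit if the solid column reads mainly dissolving, a step ahead of the reaction, so I count the solid as a clock.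

At its mean pace the gamma run clears its charge in 21.7 min, the epsilon run in 22.5 min. The time the charge of solid needs at the mean pace up to the last reading is my emptying time. It is shorter than the 25 min of Thursday's and Wednesday's flasks, so at this pace both charges pass into solution before the end. What is asked then turns on the solution, and there I commit to a direction: target rose by a factor of 1.20 for a factor of 1.29 in nucleophile, so Wednesday's flask should stand higher than Thursday's.

The forecast differs on the solid, “leaving about 15–20% undissolved at 25 min”, and gives 64% for Thursday's flask, 72% for Wednesday's flask, and for the trend it rises.

The simulation gives 68.4% for Thursday's flask and 80.9% for Wednesday's flask; with the equivalents raised, it rises, by 12 points.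

    electrophile + nucleophile → acid set free + target (k = 0.00220 /M/s)
    nucleophile + acid set free ⇌ protonated nucleophile, settled at all times (K = 2500 /M)
    solid electrophile ⇌ electrophile, rate k3*(cs3 - [electrophile]) while solid is left; crystals form when [electrophile] > cs3 (solubility = 1.10 M, k = 0.00180 /s)
    electrophile + target → side product (k = 0.00180 /M/s)
    target → over-reaction product (k = 3.40 × 10⁻⁶ /s)

The emptying time comes out short for Thursday's flask: at 25.0 min it still has 2.86% of its solid left, where the mean pace gave none, while Wednesday's flask has 0%. The same flask as Thursday's, read at 10 min, should keep 53.9% by that pace and holds 54.2%. Thursday's and Wednesday's flasks differ in the equivalents of nucleophile, and that difference is the main reason for the gap between them: Wednesday's flask stands at 80.9%, and with Thursday's equivalents at 68.4%.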